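The plan cuts C9–C11 (numbering: see remark). The ring half is an isophorone-type enone in which C6 (later CHOH) is the carbonyl, C8 the β-carbon and C9 the γ-carbon; C10 carries a CH2CO2H arm. In the key step this acid and the side-chain aldehyde condense to an acyloxycarbenium ion, which C9 of the silyl dienol ether attacks. One operation forms C9–C11, sets C9 and C11 and gives a cis-fused δ-lactone (C2–O11). It exploits the cis relation between the C9–C11 bond and the C10–C1–C2 arm of the 2-oxabicyclo[3.3.1]nonanone. After reduction at C6 the carboxyl is moved from O11 to O8 by iodolactonisation.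

Key step: step 12

Remark (numbering): atoms are numbered as in a seco-labdane: C1H2–C2(=O)–O8 (lactone), C3O2H, C4(CH3)2, C5, C6(OH), C7H2, C8(CH3 = C17), C9, C10(CH3 = C20), C11(OH), C12H2, C13(OH)(CH3), C14H=C15H2. β is the ring face that carries C4, O6, O8, C11 and C1 in the target; α is the other face.
Assumption: 1, 2, 6 and 10 are taken as commercial; (R)-1 can otherwise be made from (R)-pulegone.
Assumption: the 6-hydroxy acid of the target can close to a γ-lactone under acid, so the last steps avoid acid.

Step 1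
Reactants: 1 (R)-5-methylcyclohex-2-en-1-one; 2 1-(tert-butyldimethylsilyloxy)-1-methoxyethene
Product: 3 methyl 2-[(1S,5R)-3-(tert-butyldimethylsilyloxy)-5-methylcyclohex-2-en-1-yl]acetate
Conditions: TBSOTf (5 mol%), CH2Cl2, −78 °C; then Et3N
Reagents that add atoms: none
Why: Mukaiyama–Michael addition with silyl transfer: the ketene silyl acetal adds to the enone β-carbon (the future C10) anti to the C8 methyl group and the silyl group ends on O6, so the C5=C6 enol position stays defined; the C10 centre formed here is removed again in step 2.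

Step 2
Reactants: 3 methyl 2-[(1S,5R)-3-(tert-butyldimethylsilyloxy)-5-methylcyclohex-2-en-1-yl]acetate
Product: 4 methyl 2-[(5R)-5-methyl-3-oxocyclohex-1-en-1-yl]acetate
Conditions: Pd(OAc)2 (10 mol%), O2 (1 atm), DMSO, 60 °C
Reagents that add atoms: none
Why: Saegusa–Ito oxidation: palladation at C5 of the regiodefined silyl enol ether and β-hydride elimination of H–C10 re-form the enone, now with the acetate arm on the β-carbon; the C8 centre is not touched.

Step 3
Reactants: 4 methyl 2-[(5R)-5-methyl-3-oxocyclohex-1-en-1-yl]acetate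
Product: 5 methyl 2-[(1R,5R)-1,5-dimethyl-3-(trimethylsilyloxy)cyclohex-2-en-1-yl]acetate
Conditions: Me2CuLi (1.5 equiv), TMSCl (3 equiv), THF, −78 °C; Et3N, pentane, cold aq. NaHCO3
Reagents that add atoms: lithium dimethylcuprate [Li+].C[Cu-]C; chlorotrimethylsilane C[Si](C)(C)Cl
Why: Conjugate addition of a Gilman cuprate with TMSCl trapping: methyl adds axially to C10 anti to the equatorial C8 methyl group (trans-3,5 rule of 5-substituted cyclohexenones), which sets the quaternary C10 (CH3 α, CH2CO2Me β), and the enolate is silylated at O6 without loss of regiochemistry.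

Step 4
Reactants: 5 methyl 2-[(1R,5R)-1,5-dimethyl-3-(trimethylsilyloxy)cyclohex-2-en-1-yl]acetate; 6 prop-2-en-1-yl 2-bromo-2-methylpropanoate
Product: 7 prop-2-en-1-yl 2-[(1R,2R,4R)-2-(2-methoxy-2-oxoethyl)-2,4-dimethyl-6-oxocyclohexyl]-2-methylpropanoate
Conditions: fac-Ir(ppy)3 (1 mol%), MeCN, blue LEDs, rt
Reagents that add atoms: none
Why: Photoredox radical α-alkylation of a silyl enol ether (ATRA type): the electrophilic tertiary radical from 6 adds to C5 on the face anti to the axial C20 methyl group, which is cis to the acetate arm (C4 β), and oxidation of the α-siloxy radical with loss of the silyl group returns the C6 ketone.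

Step 5
Reactants: 7 prop-2-en-1-yl 2-[(1R,2R,4R)-2-(2-methoxy-2-oxoethyl)-2,4-dimethyl-6-oxocyclohexyl]-2-methylpropanoate
Product: 8 prop-2-en-1-yl 2-[(1R,6R)-6-(2-methoxy-2-oxoethyl)-4,6-dimethyl-2-oxocyclohex-3-en-1-yl]-2-methylpropanoate
Conditions: IBX (2.2 equiv), 4-methoxypyridine N-oxide (2.2 equiv), DMSO, rt
Reagents that add atoms: none
Why: IBX dehydrogenation of a ketone: C10 and C4 are quaternary, so unsaturation can only be introduced toward C7–C8 and a single enone should form; this erases the auxiliary C8 centre after it has controlled C10 and C5.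

Step 6
Reactants: 8 prop-2-en-1-yl 2-[(1R,6R)-6-(2-methoxy-2-oxoethyl)-4,6-dimethyl-2-oxocyclohex-3-en-1-yl]-2-methylpropanoate
Product: 9 2-[(1R,6R)-1,3-dimethyl-6-[2-methyl-1-oxo-1-(prop-2-en-1-yloxy)propan-2-yl]-5-oxocyclohex-3-en-1-yl]acetic acid
Conditions: Me3SnOH (4 equiv), 1,2-dichloroethane, 70 °C; 5% aq. HCl wash
Reagents that add atoms: trimethyltin hydroxide C[Sn](C)(C)O
Why: Ester cleavage with trimethyltin hydroxide (neutral acyl substitution): the unhindered CH2CO2Me reacts while the neopentyl-type allyl ester and the epimerisable C5–H next to the ketone are left alone.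

Step 7
Reactants: 10 (2E)-3-methylpent-2-en-4-yn-1-ol
Product: 11 (2E)-3-methylpenta-2,4-dien-1-ol
Conditions: H2 (1 atm), Lindlar catalyst, quinoline, hexane/EtOAc, rt
Reagents that add atoms: none
Why: Lindlar semi-hydrogenation: the terminal alkyne is reduced to the vinyl group and the trisubstituted (E)-alkene is kept.

Step 8
Reactants: 11 (2E)-3-methylpenta-2,4-dien-1-ol
Product: 12 [(2S,3S)-3-ethenyl-3-methyloxiran-2-yl]methanol
Conditions: Ti(OiPr)4 (10 mol%), L-(+)-DET (12 mol%), TBHP, 4 Å MS, CH2Cl2, −20 °C
Reagents that add atoms: tert-butyl hydroperoxide CC(C)(C)OO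
Why: Sharpless asymmetric epoxidation: with L-(+)-DET oxygen is delivered to the allylic alkene from the same face as for geraniol, which gives the (2S,3S)-epoxide and thereby the future C13 centre; the vinyl group is not an allylic-alcohol alkene and stays.

Step 9
Reactants: 12 [(2S,3S)-3-ethenyl-3-methyloxiran-2-yl]methanol
Product: 13 (3R)-3-methylpent-4-ene-1,3-diol
Conditions: Red-Al, THF, 0 °C → rt; aq. Rochelle salt
Reagents that add atoms: none
Why: Red-Al reduction of a 2,3-epoxy alcohol: hydride is delivered intramolecularly from the C1 alkoxyaluminate to C2, which gives the 1,3-diol and leaves the C3–O bond (C13 of the target, R) untouched.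

Step 10
Reactants: 13 (3R)-3-methylpent-4-ene-1,3-diol
Product: 14 (3R)-3-methyl-1,3-bis(triethylsilyloxy)pent-4-ene
Conditions: TESOTf (2.4 equiv), 2,6-lutidine, CH2Cl2, −78 → 0 °C
Reagents that add atoms: triethylsilyl trifluoromethanesulfonate CC[Si](CC)(CC)OS(=O)(=O)C(F)(F)F
Why: Silylation with a silyl triflate, which is reactive enough for the tertiary allylic hydroxyl as well as the primary one.

Step 11
Reactants: 14 (3R)-3-methyl-1,3-bis(triethylsilyloxy)pent-4-ene
Product: 15 (3R)-3-methyl-3-(triethylsilyloxy)pent-4-enal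
Conditions: (COCl)2 (4 equiv), DMSO (8 equiv), CH2Cl2, −78 → −40 °C; Et3N
Reagents that add atoms: none
Why: Swern oxidation of a primary triethylsilyl ether: the primary TES ether is cleaved and oxidised in the same operation, the tertiary TES ether is inert, and the silylated β-oxygen prevents retro-aldol cleavage of the aldehyde.

Step 12
Reactants: 9 2-[(1R,6R)-1,3-dimethyl-6-[2-methyl-1-oxo-1-(prop-2-en-1-yloxy)propan-2-yl]-5-oxocyclohex-3-en-1-yl]acetic acid; 15 (3R)-3-methyl-3-(triethylsilyloxy)pent-4-enal
Product: 18 cis-fused C2–O11 δ-lactone enone (allyl ester; 13-O-TES), via bis-silyl dienol ether 16 (not isolated), via O-silyl hemiacylal 17 (not isolated)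
Conditions: (i) TMSOTf (2.3 equiv), Et3N (2.4 equiv), CH2Cl2, 0 °C → rt; pentane, filtration, evaporation; (ii) 15 (1.2 equiv), TMSOTf (20 mol%), 2,6-di-tert-butyl-4-methylpyridine (30 mol%), CH2Cl2, −78 → −40 °C; aq. NaHCO3
Reagents that add atoms: none
Why: Proposed new method: TMSOTf/Et3N should convert 9 into the TMS ester and linear silyl dienol ether 16 (exo- and endocyclic dienol ethers equilibrate, only the C8=C9 isomer can cyclise); the silyl ester oxygen then adds to the TMSOTf-activated aldehyde to give O-silyl hemiacylal 17, which ionises to an acyloxycarbenium ion that is trapped by C9, the γ-carbon of the dienol ether, with loss of the silyl group to return the enone (an intramolecular vinylogous Mukaiyama aldol reaction). The closest known reactions are the intramolecular silyl-modified Sakurai and silyl-enol-ether Prins cyclisations of silyl ethers with aldehydes and the Lewis-acid additions of enol silanes to acylals; new is that a silyl ester takes the place of the silyl ether, so that a lactone and not a cyclic ether results. The δ-lactone closes in a 6-endo-trig mode at the oxocarbenium carbon (C11 and O11 both in the new ring) and exo with respect to the C8=C9 bond of the nucleophile. C9 is controlled by the tether: the C1–C2–O11 chain sits on the β face of C10 and can reach only the β lobe of C9, so the C9–C11 bond must be cis to C10–C1. C11 is controlled by the chair-like transition state, in which the side chain is equatorial and anti to the quaternary C10 (the axial alternative is syn-pentane to the C20 methyl group), which corresponds to 11S. The step needs γ- over α-attack (attack through C7 would need an eight-membered ring) and needs the tethered path to beat intermolecular aldol addition, which the low activity of TMSOTf toward free aldehydes and the amine-free, catalytic second stage are meant to secure.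

Step 13
Reactants: 18 cis-fused C2–O11 δ-lactone enone (allyl ester; 13-O-TES)
Product: 19 6β-allylic alcohol of 18
Conditions: NaBH4, CeCl3·7H2O, MeOH, −78 °C
Reagents that add atoms: none
Why: Luche reduction (1,2-reduction of the enone): hydride should attack C6 from the α face, anti to the C4 substituent on C5 and to the axial C10–C1 bond of the lactone that screens the β face, which gives the 6β-alcohol (cis to C4).

Step 14
Reactants: 19 6β-allylic alcohol of 18
Product: 20 6-O-triethylsilyl ether of 19
Conditions: TESOTf, 2,6-lutidine, CH2Cl2, −78 °C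
Reagents that add atoms: triethylsilyl trifluoromethanesulfonate CC[Si](CC)(CC)OS(=O)(=O)C(F)(F)F
Why: Silylation: the 6-hydroxyl is masked so that it cannot close a γ-lactone onto the C3 ester under the basic conditions of step 15.

Step 15
Reactants: 20 6-O-triethylsilyl ether of 19
Product: 22 7α-iodo C2–O8 bridged lactone (6-O-TES; 13-O-TES; 11-OH; allyl ester), via lithium carboxylate 21 (not isolated)
Conditions: LiOH, THF/H2O, 0 °C; then NaH2PO4 to pH 8, I2, KI, 0 °C, dark; aq. Na2S2O3
Reagents that add atoms: lithium hydroxide [Li+].[OH-]; iodine II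
Why: Saponification of the δ-lactone followed by iodolactonisation (6-exo, Markovnikov at the tertiary C8): the carboxylate on the axial C10–CH2 arm can reach C8 only from the β face and opens the α-iodonium ion anti, which sets C8 (O β, CH3 α); the trisubstituted ring alkene should react faster with iodine than the two monosubstituted alkenes.

Step 16
Reactants: 22 7α-iodo C2–O8 bridged lactone (6-O-TES; 13-O-TES; 11-OH; allyl ester)
Product: 23 deiodinated bridged lactone (6-O-TES; 13-O-TES; 11-OH; allyl ester)
Conditions: Bu3SnH, Et3B (cat.), air, toluene, 0 °C → rt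
Reagents that add atoms: none
Why: Radical dehalogenation with tributyltin hydride: the C7 iodide is replaced by hydrogen (C7 becomes CH2), and the β-acyloxy radical should be reduced faster than it can rearrange.

Step 17
Reactants: 23 deiodinated bridged lactone (6-O-TES; 13-O-TES; 11-OH; allyl ester)
Product: 24 prop-2-en-1-yl ester of the target acid
Conditions: HF·pyridine, pyridine, THF, 0 °C → rt
Reagents that add atoms: none
Why: Fluoride-mediated desilylation with buffered HF·pyridine removes both TES ethers; the hindered allyl ester keeps the C3 carboxyl from lactonising onto the freed 6-hydroxyl.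

Step 18
Reactants: 24 prop-2-en-1-yl ester of the target acid
Product: 25 target CNP0297019.1
Conditions: Pd(PPh3)4 (5 mol%), morpholine, THF, rt; work-up at pH 6
Reagents that add atoms: none
Why: Palladium(0)-catalysed deallylation (Tsuji–Trost allyl transfer to morpholine) frees the C3 acid under neutral conditions, without acid that could close the γ-lactone or ionise the tertiary allylic alcohol.

Compound list
1 | (R)-5-methylcyclohex-2-en-1-one | C[C@H]1CC(=O)C=CC1 | starting material
2 | 1-(tert-butyldimethylsilyloxy)-1-methoxyethene | C=C(OC)O[Si](C)(C)C(C)(C)C | starting material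
3 | methyl 2-[(1S,5R)-3-(tert-butyldimethylsilyloxy)-5-methylcyclohex-2-en-1-yl]acetate | COC(=O)C[C@H]1C=C(O[Si](C)(C)C(C)(C)C)C[C@H](C)C1 | intermediate
4 | methyl 2-[(5R)-5-methyl-3-oxocyclohex-1-en-1-yl]acetate | COC(=O)CC1=CC(=O)C[C@H](C)C1 | intermediate
5 | methyl 2-[(1R,5R)-1,5-dimethyl-3-(trimethylsilyloxy)cyclohex-2-en-1-yl]acetate | COC(=O)C[C@]1(C)C=C(O[Si](C)(C)C)C[C@H](C)C1 | intermediate
6 | prop-2-en-1-yl 2-bromo-2-methylpropanoate | C=CCOC(=O)C(C)(C)Br | starting material
7 | prop-2-en-1-yl 2-[(1R,2R,4R)-2-(2-methoxy-2-oxoethyl)-2,4-dimethyl-6-oxocyclohexyl]-2-methylpropanoate (C4 and the acetate arm cis, both β; C20 and C17 methyls trans) | COC(=O)C[C@@]1(C)C[C@@H](C)CC(=O)[C@H]1C(C)(C)C(=O)OCC=C | intermediate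
8 | prop-2-en-1-yl 2-[(1R,6R)-6-(2-methoxy-2-oxoethyl)-4,6-dimethyl-2-oxocyclohex-3-en-1-yl]-2-methylpropanoate | COC(=O)C[C@@]1(C)CC(C)=CC(=O)[C@H]1C(C)(C)C(=O)OCC=C | intermediate
9 | 2-[(1R,6R)-1,3-dimethyl-6-[2-methyl-1-oxo-1-(prop-2-en-1-yloxy)propan-2-yl]-5-oxocyclohex-3-en-1-yl]acetic acid | OC(=O)C[C@@]1(C)CC(C)=CC(=O)[C@H]1C(C)(C)C(=O)OCC=C | intermediate
10 | (2E)-3-methylpent-2-en-4-yn-1-ol | OC/C=C(\C)C#C | starting material
11 | (2E)-3-methylpenta-2,4-dien-1-ol | OC/C=C(\C)C=C | intermediate
12 | [(2S,3S)-3-ethenyl-3-methyloxiran-2-yl]methanol | C=C[C@]1(C)O[C@H]1CO | intermediate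
13 | (3R)-3-methylpent-4-ene-1,3-diol | C=C[C@](C)(O)CCO | intermediate
14 | (3R)-3-methyl-1,3-bis(triethylsilyloxy)pent-4-ene | C=C[C@](C)(O[Si](CC)(CC)CC)CCO[Si](CC)(CC)CC | intermediate
15 | (3R)-3-methyl-3-(triethylsilyloxy)pent-4-enal | C=C[C@](C)(O[Si](CC)(CC)CC)CC=O | intermediate
16 | bis-silyl derivative of 9: trimethylsilyl ester at C2 and 6-(trimethylsilyloxy)-6,8-diene (C6=C7, C8=C9); C5 and C10 as in 9 | C[Si](C)(C)OC(=O)C[C@@]1(C)C=C(C)C=C(O[Si](C)(C)C)[C@H]1C(C)(C)C(=O)OCC=C | intermediate (not isolated)
17 | O-silyl hemiacylal: 1-(trimethylsilyloxy)alkyl ester from the silyl ester of 16 and aldehyde 15 (both C11 epimers; C5, C10 and C13 as in 16 and 15) | C=C[C@](C)(O[Si](CC)(CC)CC)CC(O[Si](C)(C)C)OC(=O)C[C@@]1(C)C=C(C)C=C(O[Si](C)(C)C)[C@H]1C(C)(C)C(=O)OCC=C | intermediate (not isolated)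
18 | prop-2-en-1-yl ester of the 6-oxo-7-ene acid with a C2(=O)–O11 δ-lactone cis-fused at C9–C10 and a 13-O-TES ether; (5R,9S,10S,11S,13R), spatially as in 25 | C=C[C@](C)(O[Si](CC)(CC)CC)C[C@@H]1OC(=O)C[C@@]2(C)[C@@H]1C(C)=CC(=O)[C@H]2C(C)(C)C(=O)OCC=C | intermediate
19 | 6β-allylic alcohol of 18 (6-OH cis to C4; all stereocentres spatially as in 25) | C=C[C@](C)(O[Si](CC)(CC)CC)C[C@@H]1OC(=O)C[C@@]2(C)[C@@H]1C(C)=C[C@@H](O)[C@H]2C(C)(C)C(=O)OCC=C | intermediate
20 | 6-O-triethylsilyl ether of 19 | C=C[C@](C)(O[Si](CC)(CC)CC)C[C@@H]1OC(=O)C[C@@]2(C)[C@@H]1C(C)=C[C@@H](O[Si](CC)(CC)CC)[C@H]2C(C)(C)C(=O)OCC=C | intermediate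
21 | lithium carboxylate from 20 with the δ-lactone opened (C2 carboxylate, free 11-OH, 7-ene; stereocentres as in 20) | C=C[C@](C)(O[Si](CC)(CC)CC)C[C@H](O)[C@H]1C(C)=C[C@@H](O[Si](CC)(CC)CC)[C@@H](C(C)(C)C(=O)OCC=C)[C@@]1(C)CC(=O)[O-].[Li+] | intermediate (not isolated)
22 | 7α-iodo bridged lactone: C2(=O)–O8 lactone of the 2-oxabicyclo[3.3.1]nonan-3-one type, iodine at C7 trans to O8, 6-O-TES, 13-O-TES, free 11-OH, allyl ester; other stereocentres as in 25 | C=C[C@](C)(O[Si](CC)(CC)CC)C[C@H](O)[C@@H]1[C@]2(C)CC(=O)O[C@@]1(C)[C@H](I)[C@@H](O[Si](CC)(CC)CC)[C@H]2C(C)(C)C(=O)OCC=C | intermediate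
23 | 6,13-bis-O-triethylsilyl ether of the prop-2-en-1-yl ester of 25 | C=C[C@](C)(O[Si](CC)(CC)CC)C[C@H](O)[C@@H]1[C@]2(C)CC(=O)O[C@@]1(C)C[C@@H](O[Si](CC)(CC)CC)[C@H]2C(C)(C)C(=O)OCC=C | intermediate
24 | prop-2-en-1-yl ester of 25 | C=C[C@](C)(O)C[C@H](O)[C@@H]1[C@]2(C)CC(=O)O[C@@]1(C)C[C@@H](O)[C@H]2C(C)(C)C(=O)OCC=C | intermediate
25 | 2-[(1S,5R,6R,7R,9S)-9-[(1S,3R)-1,3-dihydroxy-3-methylpent-4-en-1-yl]-7-hydroxy-1,5-dimethyl-3-oxo-2-oxabicyclo[3.3.1]nonan-6-yl]-2-methylpropanoic acid (CNP0297019.1) | C=C[C@](C)(O)C[C@H](O)[C@@H]1[C@]2(C)CC(=O)O[C@@]1(C)C[C@@H](O)[C@H]2C(C)(C)C(=O)O | target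

Total step count: 18
Longest linear sequence: 13 steps (steps 1–6 and 12–18, from 1)

Steps most likely to fail

Step 12 (Proposed new method). The silyl ester may capture the activated aldehyde too slowly. Intermolecular aldol addition from the open α face, enolisation of the aldehyde, or epimerisation at C5 through the cross-conjugated dienol ether could then compete with the tethered cyclisation.

Step 4. The C5–C4 bond is formed between a carbon next to the quaternary C10 and a tertiary radical. Slow addition, reduction of the radical, or loss of the silyl enol ether before it reacts could stop the step. The fallback replaces the radical by a stabilised cation and sets out from 5. A Nicholas reaction with the Co2(CO)6 complex of 2-methylbut-3-yn-2-ol and BF3·OEt2 gives the cobalt-complexed propargyl ketone F1, with the same facial preference (anti to the axial C20 methyl group). Ceric ammonium nitrate frees the alkyne F2. RuCl3/NaIO4 cleaves the terminal alkyne to the acid F3, and allyl bromide/K2CO3 in DMF gives the allyl ester. The fallback comes back at 7.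

Step 15. Chemoselectivity may be lost: iodine may attack the side-chain vinyl group with participation of the free 11-hydroxyl, or hydroxide may attack the allyl ester or a silyl ether. The fallback moves the carboxyl by conjugate addition before the ketone is reduced and sets out from 18. LiOH at 0 °C opens the δ-lactone to the enone hydroxy acid F4. With catalytic DBU the carboxylic acid adds to C8 of the enone (intramolecular oxa-Michael addition, only possible from the β face) to give the keto lactone F5. NaBH4 at −40 °C reduces the C6 ketone from the exo (α) face of the bridged bicycle to the 6β-alcohol F6. HF·pyridine then removes the 13-O-TES group. The fallback comes back at 24.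

Further compounds
F1 | step 4 | hexacarbonyldicobalt complex of the alkyne F2 | COC(=O)C[C@@]1(C)C[C@@H](C)CC(=O)[C@H]1C(C)(C)C#C.[Co].[Co].[C-]#[O+].[C-]#[O+].[C-]#[O+].[C-]#[O+].[C-]#[O+].[C-]#[O+]
F2 | step 4 | methyl 2-[(1R,2R,5R)-1,5-dimethyl-2-(2-methylbut-3-yn-2-yl)-3-oxocyclohexyl]acetate | COC(=O)C[C@@]1(C)C[C@@H](C)CC(=O)[C@H]1C(C)(C)C#C
F3 | step 4 | 2-[(1R,2R,4R)-2-(2-methoxy-2-oxoethyl)-2,4-dimethyl-6-oxocyclohexyl]-2-methylpropanoic acid | COC(=O)C[C@@]1(C)C[C@@H](C)CC(=O)[C@H]1C(C)(C)C(=O)O
F4 | step 15 | enone hydroxy acid from 18 (C2 acid, free 11-OH, 6-oxo-7-ene; 13-O-TES; allyl ester) | C=C[C@](C)(O[Si](CC)(CC)CC)C[C@H](O)[C@H]1C(C)=CC(=O)[C@@H](C(C)(C)C(=O)OCC=C)[C@@]1(C)CC(=O)O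
F5 | step 15 | 6-oxo bridged C2–O8 lactone (11-OH; 13-O-TES; allyl ester) | C=C[C@](C)(O[Si](CC)(CC)CC)C[C@H](O)[C@@H]1[C@]2(C)CC(=O)O[C@@]1(C)CC(=O)[C@H]2C(C)(C)C(=O)OCC=C
F6 | step 15 | 13-O-triethylsilyl ether of 24 | C=C[C@](C)(O[Si](CC)(CC)CC)C[C@H](O)[C@@H]1[C@]2(C)CC(=O)O[C@@]1(C)C[C@@H](O)[C@H]2C(C)(C)C(=O)OCC=C
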